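**Retrosynthetic overview**

1. Target ⇒ the same skeleton with the quinone masked as its 11,12,14-trimethoxyarene; the last step is an oxidative demethylation with no skeletal change.
2. C7–C8 bond (seven-membered ring B) ⇒ an aryllithium adding to the carbonyl of a trans-fused γ-lactone; the lactone C(=O)–O–C10 unit becomes the hemiketal bridge.
3. Ring A and the lactone ring ⇒ one enantioselective, proton-initiated cation–olefin bicyclisation of an acyclic (3Z)-4-(arylmethyl)-8-methylnona-3,7-dienoic acid; this sets C5 and C10, and C7 then follows from the bridge.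
4. (3Z)-Dienoic acid ⇒ oxidation of the homoallylic alcohol obtained by hydroxyl-directed syn-carbomagnesiation of ArCH2–C≡C–CH2CH2OH with homoprenylmagnesium bromide; alkynol ⇒ benzylic chloride + but-3-yn-1-ol; arene ⇒ 1,2,4-trimethoxybenzene.
5. Ring order: arene (bought) → ring A and the five-membered oxygen ring together → ring B (closing the oxabicyclo[3.2.1]octane) → quinone by oxidation.

Assumption: icetexane numbering is used (C5 ring-fusion CH, C7 hemiketal carbon, C10 oxygenated quaternary carbon, C20 benzylic CH2); the SMILES is read as (5R,7S,10S), with H-5 and the 7,10-oxygen bridge on the same face, and the bridged hemiketal is taken to be the stable tautomer as drawn.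

**Route**

Step 1
Reactants: 1 1,2,4-trimethoxybenzene
Product: 3 2-(2,3,6-trimethoxyphenyl)propan-2-ol, via aryllithium 2 (not isolated)
Conditions: n-BuLi (1.1 equiv), THF, 0 °C to rt; acetone, −78 °C to rt; sat. aq NH4Cl
Reagents that add atoms: acetone, CC(C)=O
Why: Directed ortho-metalation removes the proton flanked by two methoxy groups and the aryllithium adds to acetone (1,2-addition); no stereocentre is formed.

Step 2
Reactants: 3 2-(2,3,6-trimethoxyphenyl)propan-2-ol
Product: 4 1,2,4-trimethoxy-3-(propan-2-yl)benzene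
Conditions: Et3SiH (3 equiv), CF3CO2H (10 equiv), CH2Cl2, 0 °C to rt
Reagents that add atoms: none
Why: Ionic hydrogenation, in which the acid ionises the tertiary benzylic alcohol to a cation stabilised by the two ortho methoxy groups and the silane delivers hydride.

Step 3
Reactants: 4 1,2,4-trimethoxy-3-(propan-2-yl)benzene
Product: 5 1-bromo-2,4,5-trimethoxy-3-(propan-2-yl)benzene
Conditions: N-bromosuccinimide (1.05 equiv), MeCN, 0 °C to rt
Reagents that add atoms: N-bromosuccinimide, O=C1CCC(=O)N1Br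
Why: Electrophilic aromatic bromination goes to the one free position that is para to a methoxy group and ortho to another (the future C8), where the bromine serves as blocking group and later as lithiation handle.

Step 4
Reactants: 5 1-bromo-2,4,5-trimethoxy-3-(propan-2-yl)benzene
Product: 6 1-bromo-2-(chloromethyl)-3,4,6-trimethoxy-5-(propan-2-yl)benzene
Conditions: (CH2O)n, HCl (gas), ZnCl2 (20 mol%), AcOH, 45 °C
Reagents that add atoms: formaldehyde (from paraformaldehyde), C=O; hydrogen chloride, Cl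
Why: Blanc chloromethylation can only occur at the single remaining aromatic C–H (ortho to a methoxy group, the future C9), so the regiochemistry is fixed by the bromine introduced in step 3.

Step 5
Reactants: 6 1-bromo-2-(chloromethyl)-3,4,6-trimethoxy-5-(propan-2-yl)benzene; 7 but-3-yn-1-ol
Product: 8 5-[2-bromo-3,5,6-trimethoxy-4-(propan-2-yl)phenyl]pent-3-yn-1-ol
Conditions: CuI (10 mol%), Cs2CO3 (1.5 equiv), MeCN, 50 °C
Reagents that add atoms: none
Why: Copper-catalysed sp–sp3 coupling of a terminal alkyne with an activated benzylic chloride (Sonogashira-type alkynylation) tolerates the free hydroxyl and the hindered aryl bromide.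

Step 6
Reactants: 8 5-[2-bromo-3,5,6-trimethoxy-4-(propan-2-yl)phenyl]pent-3-yn-1-ol; 9 5-bromo-2-methylpent-2-ene
Product: 12 (3Z)-4-{[2-bromo-3,5,6-trimethoxy-4-(propan-2-yl)phenyl]methyl}-8-methylnona-3,7-dien-1-ol, via Grignard reagent 10 (not isolated), via alkenylmagnesium alkoxide 11 (not isolated)
Conditions: Mg, THF (Grignard from 9, 3 equiv); Fe(acac)3 (10 mol%), THF, 0 °C to rt; sat. aq NH4Cl
Reagents that add atoms: none
Why: Alkoxide-directed, iron-catalysed syn-carbomagnesiation of a homopropargylic alcohol puts the alkyl group on the distal alkyne carbon and the metal (then H) on the proximal one from the same face, so the arylmethyl group ends up cis to the CH2CH2OH chain (3Z).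

Step 7
Reactants: 12 (3Z)-4-{[2-bromo-3,5,6-trimethoxy-4-(propan-2-yl)phenyl]methyl}-8-methylnona-3,7-dien-1-ol
Product: 14 (3Z)-4-{[2-bromo-3,5,6-trimethoxy-4-(propan-2-yl)phenyl]methyl}-8-methylnona-3,7-dienoic acid, via aldehyde 13 (not isolated)
Conditions: 2,2,6,6-tetramethylpiperidin-1-oxyl (20 mol%), PhI(OAc)2 (2.2 equiv), MeCN/H2O (1:1), 0 °C to rt
Reagents that add atoms: water, O
Why: Oxoammonium-mediated oxidation of the primary alcohol through the aldehyde hydrate to the acid runs near neutral pH, so the skipped trisubstituted alkenes neither migrate nor isomerise.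

Step 8
Reactants: 14 (3Z)-4-{[2-bromo-3,5,6-trimethoxy-4-(propan-2-yl)phenyl]methyl}-8-methylnona-3,7-dienoic acid
Product: 15 (3aR,7aS)-7a-{[2-bromo-3,5,6-trimethoxy-4-(propan-2-yl)phenyl]methyl}-4,4-dimethylhexahydro-1-benzofuran-2(3H)-one
Conditions: SnCl4 (2.5 equiv) precomplexed 1:1 with (S)-2'-[(2-fluorophenyl)methoxy]-1,1'-binaphthalen-2-ol, toluene, −78 °C, 3 d; H2O; recrystallisation (hexane/EtOAc) to ≥99% ee
Reagents that add atoms: none
Why: Proposed new method: the SnCl4-acidified chiral binaphthol protonates the terminal isopropylidene and starts a concerted chair-like anti addition across the C3=C4 alkene (new C–C bond on one face, carboxyl oxygen on the other), which forms ring A and the lactone ring in one operation and turns the cis arrangement of CH2Ar and CH2CO2H into the trans-fused lactone with both ring-fusion centres (3aR,7aS) set, the S reagent being chosen as the mirror image of the R reagent that gives natural-series ambrox-type folding (the bromine atom allows X-ray confirmation of the absolute sense); closest known reaction type: Lewis acid-assisted chiral Brønsted acid-induced enantioselective protonative cyclisation of homopolyprenyl alcohols and acids to ambrox-type ethers and sclareolide-type trans-lactones.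

Step 9
Reactants: 15 (3aR,7aS)-7a-{[2-bromo-3,5,6-trimethoxy-4-(propan-2-yl)phenyl]methyl}-4,4-dimethylhexahydro-1-benzofuran-2(3H)-one
Product: 18 (5R,7S,10S)-11,12,14-trimethoxy-7,10-epoxyicetexa-8,11,13-trien-7-ol, via aryllithium 16 (not isolated), via lithium lactolate 17 (not isolated)
Conditions: t-BuLi (2.2 equiv), THF/Et2O (4:1), −100 °C, then −78 °C, 1 h; sat. aq NH4Cl
Reagents that add atoms: none
Why: Parham cyclisation, in which bromine–lithium exchange outruns carbonyl attack at −100 °C and the aryllithium adds intramolecularly to the lactone carbonyl to close ring B, the tetrahedral adduct being the bridged lactolate whose C7 configuration (S) is dictated by the oxygen bridge from C10.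

Step 10
Reactants: 18 (5R,7S,10S)-11,12,14-trimethoxy-7,10-epoxyicetexa-8,11,13-trien-7-ol
Product: 19 (5R,7S,10S)-7-hydroxy-12-methoxy-7,10-epoxyicetexa-8,12-diene-11,14-dione
Conditions: (NH4)2Ce(NO3)6 (2.5 equiv), MeCN/H2O (2:1), 0 °C, 20 min
Reagents that add atoms: water, O
Why: Oxidative demethylation of the para-dimethoxy pair (C11 and C14) gives the p-quinone and keeps the C12 methoxy group, leaves the three stereocentres untouched, and the electron-poor acylquinone carbonyl favours the closed hemiketal.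

**Compound list**

1 | 1,2,4-trimethoxybenzene | COc1ccc(OC)c(OC)c1 | starting material
2 | (2,3,6-trimethoxyphenyl)lithium | COc1ccc(OC)c([Li])c1OC | intermediate
3 | 2-(2,3,6-trimethoxyphenyl)propan-2-ol | COc1ccc(OC)c(C(C)(C)O)c1OC | intermediate
4 | 1,2,4-trimethoxy-3-(propan-2-yl)benzene | COc1ccc(OC)c(C(C)C)c1OC | intermediate
5 | 1-bromo-2,4,5-trimethoxy-3-(propan-2-yl)benzene | COc1cc(Br)c(OC)c(C(C)C)c1OC | intermediate
6 | 1-bromo-2-(chloromethyl)-3,4,6-trimethoxy-5-(propan-2-yl)benzene | COc1c(CCl)c(Br)c(OC)c(C(C)C)c1OC | intermediate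
7 | but-3-yn-1-ol | OCCC#C | starting material
8 | 5-[2-bromo-3,5,6-trimethoxy-4-(propan-2-yl)phenyl]pent-3-yn-1-ol | OCCC#CCc1c(Br)c(OC)c(C(C)C)c(OC)c1OC | intermediate
9 | 5-bromo-2-methylpent-2-ene | CC(C)=CCCBr | starting material
10 | (4-methylpent-3-en-1-yl)magnesium bromide | CC(C)=CCC[Mg]Br | intermediate
11 | bromomagnesium (3E)-3-(bromomagnesio)-4-{[2-bromo-3,5,6-trimethoxy-4-(propan-2-yl)phenyl]methyl}-8-methylnona-3,7-dien-1-olate | Br[Mg]OCC/C([Mg]Br)=C(/CCC=C(C)C)Cc1c(Br)c(OC)c(C(C)C)c(OC)c1OC | intermediate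
12 | (3Z)-4-{[2-bromo-3,5,6-trimethoxy-4-(propan-2-yl)phenyl]methyl}-8-methylnona-3,7-dien-1-ol | OCC/C=C(/CCC=C(C)C)Cc1c(Br)c(OC)c(C(C)C)c(OC)c1OC | intermediate
13 | (3Z)-4-{[2-bromo-3,5,6-trimethoxy-4-(propan-2-yl)phenyl]methyl}-8-methylnona-3,7-dienal | O=CC/C=C(/CCC=C(C)C)Cc1c(Br)c(OC)c(C(C)C)c(OC)c1OC | intermediate
14 | (3Z)-4-{[2-bromo-3,5,6-trimethoxy-4-(propan-2-yl)phenyl]methyl}-8-methylnona-3,7-dienoic acid | OC(=O)C/C=C(/CCC=C(C)C)Cc1c(Br)c(OC)c(C(C)C)c(OC)c1OC | intermediate
15 | (3aR,7aS)-7a-{[2-bromo-3,5,6-trimethoxy-4-(propan-2-yl)phenyl]methyl}-4,4-dimethylhexahydro-1-benzofuran-2(3H)-one (trans-fused lactone) | COc1c(OC)c(C(C)C)c(OC)c(Br)c1C[C@@]23CCCC(C)(C)[C@H]2CC(=O)O3 | intermediate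
16 | [2-{[(3aR,7aS)-4,4-dimethyl-2-oxooctahydro-1-benzofuran-7a-yl]methyl}-3,4,6-trimethoxy-5-(propan-2-yl)phenyl]lithium | COc1c(OC)c(C(C)C)c(OC)c([Li])c1C[C@@]23CCCC(C)(C)[C@H]2CC(=O)O3 | intermediate
17 | lithium (5R,7S,10S)-11,12,14-trimethoxy-7,10-epoxyicetexa-8,11,13-trien-7-olate | COc1c(C(C)C)c(OC)c2c(C[C@@]34CCCC(C)(C)[C@H]3C[C@]2(O[Li])O4)c1OC | intermediate
18 | (5R,7S,10S)-11,12,14-trimethoxy-7,10-epoxyicetexa-8,11,13-trien-7-ol (bridged hemiketal; H-5 syn to the oxygen bridge) | COc1c(C(C)C)c(OC)c2c(C[C@@]34CCCC(C)(C)[C@H]3C[C@]2(O)O4)c1OC | intermediate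
19 | (5R,7S,10S)-7-hydroxy-12-methoxy-7,10-epoxyicetexa-8,12-diene-11,14-dione | COC1=C(C(C)C)C(=O)C2=C(C[C@@]34CCCC(C)(C)[C@H]3C[C@]2(O)O4)C1=O | target

**Step count and risks**

Total step count: 10. Longest linear sequence: 10 steps (from 1).

Steps most likely to fail:

Step 8. The risks are modest enantioselectivity, protonation of the internal alkene (giving a monocyclic lactone), and a stepwise pathway that erodes the trans ring fusion; tin binding to the methoxy groups may also demand more reagent. The fallback sets out from 14 and comes back at 15, taking the chirality from an epoxide instead of a chiral proton source. Shi epoxidation of the terminal alkene of 14 (KHSO5, K2CO3, buffered MeCN/H2O, 0 °C, partial conversion) uses the fructose-derived ketone 1,2:4,5-di-O-isopropylidene-D-erythro-hexo-2,3-diulo-2,6-pyranose, or its enantiomer if that is the one giving 7R. It gives (3Z)-4-{[2-bromo-3,5,6-trimethoxy-4-(propan-2-yl)phenyl]methyl}-6-[(2R)-3,3-dimethyloxiran-2-yl]hex-3-enoic acid F6. BF3·OEt2 in CH2Cl2 at −78 °C then opens the epoxide at its tertiary carbon and drives the same chair-like bicyclisation with carboxyl capture to the hydroxy lactone (3aR,5R,7aS)-7a-{[2-bromo-3,5,6-trimethoxy-4-(propan-2-yl)phenyl]methyl}-5-hydroxy-4,4-dimethylhexahydro-1-benzofuran-2(3H)-one F7. NaH, CS2 and MeI convert it to the S-methyl xanthate F8, and Barton–McCombie reduction (Bu3SnH, 2,2'-azobis(2-methylpropionitrile), toluene, 80 °C) removes the oxygen to give 15.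

Step 6. The risks are iron-mediated attack on the aryl bromide, deprotonation of the doubly activated ArCH2–C≡C position, and β-hydride loss from the Grignard reagent. The fallback sets out from 6 and 9 and comes back at 14, building the trisubstituted alkene by two stereoretentive cross-couplings on a bromoboration template. Compound 9 with lithium acetylide–ethylenediamine complex in DMSO gives 6-methylhept-5-en-1-yne F1. Syn-bromoboration with BBr3 (CH2Cl2, −78 °C) followed by pinacol gives 2-[(1Z)-2-bromo-6-methylhepta-1,5-dien-1-yl]-4,4,5,5-tetramethyl-1,3,2-dioxaborolane F2. Zinc insertion into 6 (Zn, LiCl, THF) gives {[2-bromo-3,5,6-trimethoxy-4-(propan-2-yl)phenyl]methyl}zinc chloride F3. Negishi coupling of F2 with F3 (Pd(PPh3)4, THF, rt) replaces the vinylic bromine with retention and gives the alkenylboronate 2-[(1Z)-2-{[2-bromo-3,5,6-trimethoxy-4-(propan-2-yl)phenyl]methyl}-6-methylhepta-1,5-dien-1-yl]-4,4,5,5-tetramethyl-1,3,2-dioxaborolane F4. Suzuki coupling with methyl bromoacetate (Pd(OAc)2, P(o-tol)3, K3PO4, THF/H2O) gives methyl (3Z)-4-{[2-bromo-3,5,6-trimethoxy-4-(propan-2-yl)phenyl]methyl}-8-methylnona-3,7-dienoate F5. LiOH (THF/H2O, 0 °C) then gives 14.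

Step 9. The risks are proton transfer from the lactone α-CH2 to the aryllithium and the strain of closing the seven-membered ring onto a trans-fused lactone. The fallback sets out from 15 and comes back at 18, doing the ring closure at the aldehyde oxidation level. i-Bu2AlH (CH2Cl2, −78 °C) reduces 15 to the lactol (3aR,7aS)-7a-{[2-bromo-3,5,6-trimethoxy-4-(propan-2-yl)phenyl]methyl}-4,4-dimethyloctahydro-1-benzofuran-2-ol F9. After deprotonation with MeLi and bromine–lithium exchange with t-BuLi (THF, −78 °C), the aryl anion adds to the aldehyde tautomer and gives (5R,10S)-11,12,14-trimethoxyicetexa-8,11,13-triene-7,10-diol F10 as a C7 epimer mixture. MnO2 (CH2Cl2, rt) oxidises the benzylic alcohol selectively, and the resulting 10-hydroxy-7-ketone closes to 18.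

Further compounds
F1 | step 6 | 6-methylhept-5-en-1-yne | C#CCCC=C(C)C
F2 | step 6 | 2-[(1Z)-2-bromo-6-methylhepta-1,5-dien-1-yl]-4,4,5,5-tetramethyl-1,3,2-dioxaborolane | CC(C)=CCC/C(Br)=C/B1OC(C)(C)C(C)(C)O1
F3 | step 6 | {[2-bromo-3,5,6-trimethoxy-4-(propan-2-yl)phenyl]methyl}zinc chloride | Cl[Zn]Cc1c(Br)c(OC)c(C(C)C)c(OC)c1OC
F4 | step 6 | 2-[(1Z)-2-{[2-bromo-3,5,6-trimethoxy-4-(propan-2-yl)phenyl]methyl}-6-methylhepta-1,5-dien-1-yl]-4,4,5,5-tetramethyl-1,3,2-dioxaborolane | CC(C)=CCC/C(Cc1c(Br)c(OC)c(C(C)C)c(OC)c1OC)=C/B2OC(C)(C)C(C)(C)O2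
F5 | step 6 | methyl (3Z)-4-{[2-bromo-3,5,6-trimethoxy-4-(propan-2-yl)phenyl]methyl}-8-methylnona-3,7-dienoate | COC(=O)C/C=C(/CCC=C(C)C)Cc1c(Br)c(OC)c(C(C)C)c(OC)c1OC
F6 | step 8 | (3Z)-4-{[2-bromo-3,5,6-trimethoxy-4-(propan-2-yl)phenyl]methyl}-6-[(2R)-3,3-dimethyloxiran-2-yl]hex-3-enoic acid | OC(=O)C/C=C(/CC[C@H]1OC1(C)C)Cc1c(Br)c(OC)c(C(C)C)c(OC)c1OC
F7 | step 8 | (3aR,5R,7aS)-7a-{[2-bromo-3,5,6-trimethoxy-4-(propan-2-yl)phenyl]methyl}-5-hydroxy-4,4-dimethylhexahydro-1-benzofuran-2(3H)-one | COc1c(OC)c(C(C)C)c(OC)c(Br)c1C[C@@]23CC[C@@H](O)C(C)(C)[C@H]2CC(=O)O3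
F8 | step 8 | O-[(3aR,5R,7aS)-7a-{[2-bromo-3,5,6-trimethoxy-4-(propan-2-yl)phenyl]methyl}-4,4-dimethyl-2-oxooctahydro-1-benzofuran-5-yl] S-methyl carbonodithioate | COc1c(OC)c(C(C)C)c(OC)c(Br)c1C[C@@]23CC[C@@H](OC(=S)SC)C(C)(C)[C@H]2CC(=O)O3
F9 | step 9 | (3aR,7aS)-7a-{[2-bromo-3,5,6-trimethoxy-4-(propan-2-yl)phenyl]methyl}-4,4-dimethyloctahydro-1-benzofuran-2-ol (C2 anomers) | COc1c(OC)c(C(C)C)c(OC)c(Br)c1C[C@@]23CCCC(C)(C)[C@H]2CC(O)O3
F10 | step 9 | (5R,10S)-11,12,14-trimethoxyicetexa-8,11,13-triene-7,10-diol (C7 epimers) | COc1c(C(C)C)c(OC)c2c(C[C@@]3(O)CCCC(C)(C)[C@H]3CC2O)c1OC
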